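**Retrosynthetic overview**

1. Lamesticumin C ⇐ reductive desulfonylation ⇐ Stork–Danheiser union (bond C11'–C9') of a ring A/B primary iodide (3β-silyloxy, 8-methylene, C9–CH2CH2I) with a ring A'/B' vinylogous ester.
2. Iodide ⇐ Δ8 C9-enol triflate (vinylation, two hydroborations, methylenation); vinylogous ester ⇐ 7',9'-dione made by oxidative excision of an isopropenyl group.
3. Both halves ⇐ one trans-decalin β-keto sulfone ⇐ (R)-carvone + methyl isobutyrate + phenyl vinyl sulfone in a Michael/Michael/Claisen cascade whose last event closes ring A through C2–C3.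
4. Enabling feature: in each decalin C3 is an oxygenated carbon next to the quaternary, non-enolisable C4, and C5/C10 are the β/α carbons of a ring B enone whose carbonyl carbon C9 is the carbon that later carries the linker. One enolate relay can therefore make C4–C5, C10–C1 and C2–C3, with the carvone stereocentre (C7) controlling C5 and C10.
5. Ring order: ring B is bought (carvone), ring A is closed in the cascade (likewise A'/B'); the halves are joined last. The sulfone first activates C2, then masks the C3/C3' ketone, and is removed.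

Key step: step 1

Remark on numbering: each decalin is numbered like a drimane (C1–C10, linker carbon C11 on C9); primes mark the enone half and are used from step 12 on. α/β mean opposite to/same side as the C10 methyl group.
Remark on the chemistry: the sulfone-bearing centre C2 (C2') is carried as a mixture of epimers, because it is deleted by desulfonylation.

**Route**

Step 1
Reactants: 1 (R)-(−)-carvone; 2 methyl isobutyrate; 3 phenyl vinyl sulfone
Product: 7 trans-decalin β-keto sulfone [7α-isopropenyl-4,4,10β-trimethyl-2-(phenylsulfonyl)decalin-3,9-dione; 5α-H], via lithium ester enolate 4 (not isolated), via Michael-adduct enolate 5 (not isolated), via α-lithio sulfone 6 (not isolated)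
Conditions: LiN(i-Pr)2 (1.05 equiv), 2, THF, −78 °C; add 1 and DMPU, −78 °C to rt; add 3, −40 to 40 °C; aq NH4Cl
Reagents that add atoms: none
Why: Proposed new method: enolate 4 adds 1,4 to the enone of 1 (C4–C5), the tetrasubstituted enolate 5 adds through C10 to the vinyl sulfone (C10–C1), and the α-sulfonyl carbanion 6 acylates the non-enolisable ester carbonyl C3 (C2–C3) with loss of methoxide, which then deprotonates the β-keto sulfone and makes the sequence irreversible. The closest known reaction types are Michael–Michael-initiated ring closures (MIMIRC), the Michael–Claisen cyclisation and the base-mediated sulfone–ester Dieckmann condensation; each elementary step is known, their three-component merger on an α-methyl enone is not. Ring A closes in the 6-exo-trig mode (carbanion C2 onto ester C3), ring B being carried in from carvone. C5 is set by the C7 isopropenyl group (axial attack anti to it, as in other conjugate additions to carvone), and C10 by the new C5 substituent (the sulfone is taken up anti to the pseudo-axial ester arm, which puts C1 and C4 trans and leads to the trans-decalin); C2 is uncontrolled and deleted later. The step needs 1,4- over 1,2-addition (hindered α,α-disubstituted ester enolate in THF/DMPU, warmed so that any 1,2-adduct reverts) and closure on C3 rather than on the C9 ketone; attack of C2 on C9 would give a cyclobutanol, and closure of a C8 enolate on C3 would give a bridged β-diketone that cannot form a stabilised enolate and reverts, whereas the β-keto sulfone enolate is a thermodynamic sink.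

Step 2
Reactants: 7 trans-decalin β-keto sulfone
Product: 9 4,4,10β-trimethyl-2-(phenylsulfonyl)decalin-3,9-dione (5α-H), via α-methoxy hydroperoxide 8 (not isolated)
Conditions: O3, MeOH/CH2Cl2, −78 °C; then FeSO4·7H2O, PhSH, −78 °C to rt
Reagents that add atoms: none
Why: ozonolysis in methanol converts the isopropenyl group into an α-methoxy hydroperoxide, divalent iron cleaves it to an alkoxy radical, β-scission expels methyl acetate, and the C7 radical takes hydrogen from the thiol (ozonolytic hydrodealkenylation), which removes the stereocontrol element without touching C5 or C10.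

Step 3
Reactants: 9 dealkenylated β-keto sulfone
Product: 11 Δ8 C9-enol triflate of 9, via dipotassium dianion 10 (not isolated)
Conditions: KN(SiMe3)2 (2.2 equiv), THF, −78 °C; PhNTf2 (1.05 equiv), −78 to 0 °C
Reagents that add atoms: N-phenylbis(trifluoromethanesulfonimide), O=S(=O)(N(c1ccccc1)S(=O)(=O)C(F)(F)F)C(F)(F)F
Why: the first equivalent of base stores C3 as the stabilised β-keto sulfone enolate, and the second forms the more nucleophilic C9 ketone enolate (only towards C8, since C10 is quaternary), which should be O-sulfonylated selectively (enol triflate formation from a dianion).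

Step 4
Reactants: 11 sulfonyl keto enol triflate
Product: 12 3-oxo Δ8 C9-enol triflate
Conditions: SmI2 (2.5 equiv), THF/MeOH, −78 °C
Reagents that add atoms: none
Why: divalent samarium cleaves the C–S bond α to the ketone (reductive desulfonylation of a β-keto sulfone) much faster than it attacks an enol triflate or a simple ketone, and methanol protonates the samarium enolate.

Step 5
Reactants: 12 3-oxo enol triflate
Product: 13 3β-hydroxy Δ8 C9-enol triflate
Conditions: NaBH4, MeOH/THF, 0 °C
Reagents that add atoms: none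
Why: hydride should attack C3 from the α face, away from the axial 4β- and 10β-methyl groups, giving the equatorial 3β-alcohol (substrate-controlled ketone reduction).

Step 6
Reactants: 13 3β-hydroxy enol triflate
Product: 14 3β-triethylsilyloxy Δ8 C9-enol triflate
Conditions: Et3SiOTf, 2,6-lutidine, CH2Cl2, 0 °C
Reagents that add atoms: triethylsilyl triflate, CC[Si](CC)(CC)OS(=O)(=O)C(F)(F)F
Why: silylation with the silyl triflate protects the hindered neopentyl alcohol as an ether that survives bases, boranes and organolithiums but falls to aqueous acid at the end.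

Step 7
Reactants: 14 silyl-protected enol triflate
Product: 15 9-vinyl Δ8 diene (3β-triethylsilyloxy)
Conditions: Bu3SnCH=CH2, Pd(PPh3)4 (5 mol %), LiCl, THF, 65 °C
Reagents that add atoms: tributyl(vinyl)tin, C=C[Sn](CCCC)(CCCC)CCCC
Why: Stille coupling of a cyclohexenyl triflate with a vinylstannane under zerovalent palladium with LiCl is reliable even next to a quaternary carbon and brings in both linker carbons.

Step 8
Reactants: 15 diene
Product: 17 primary alcohol [2-(Δ8-en-9-yl)ethanol], via B-alkyl-9-BBN adduct 16 (not isolated)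
Conditions: 9-BBN-H, THF, 0 °C to rt; then NaOH (aq), H2O2, 0 °C
Reagents that add atoms: hydrogen peroxide, OO
Why: the bulky borane adds anti-Markovnikov to the monosubstituted vinyl group only and leaves the hindered trisubstituted ring alkene untouched (hydroboration–oxidation).

Step 9
Reactants: 17 primary alcohol
Product: 18 primary iodide (Δ8 retained)
Conditions: I2, PPh3, imidazole, CH2Cl2, 0 °C
Reagents that add atoms: iodine, II
Why: Appel-type iodination of an unhindered primary alcohol is done before any oxygen is placed on C8, so no cyclic ether can form.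

Step 10
Reactants: 18 primary iodide
Product: 20 8-oxo-9β-(2-iodoethyl) compound (9α-H), via 8α-boryl intermediate 19 (not isolated)
Conditions: BH3·SMe2, CH2Cl2, 0 °C to rt; then [C5H5NH][CrO3Cl], CH2Cl2, 40 °C
Reagents that add atoms: pyridinium chlorochromate, [O-][Cr](=O)(=O)Cl.c1cc[nH+]cc1
Why: borane should add syn from the α face, anti to the C10 methyl group, placing boron on C8 and hydrogen on C9 (9α-H, side chain β and equatorial, also the thermodynamic epimer), and hexavalent chromium oxidises the C–B bond directly to the ketone (hydroboration–chromate oxidation), so no alkoxide ever sits next to the iodide.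

Step 11
Reactants: 20 8-ketone
Product: 21 ring A/B iodide [3β-triethylsilyloxy-8-methylene-9β-(2-iodoethyl)]
Conditions: Cp2TiMe2, toluene/THF, 65 °C
Reagents that add atoms: dimethyltitanocene, [CH3-].[CH3-].[Ti+4].c1cc[cH-]c1.c1cc[cH-]c1
Why: Petasis methylenation uses a non-basic titanium carbene, so the C9 centre is not epimerised, the γ-iodo ketone cannot close to a cyclopropane, and the iodide is not alkylated as it would be by a phosphorus ylide.

Step 12
Reactants: 7 trans-decalin β-keto sulfone
Product: 23 8-methyl derivative of 7 (C8 epimers), via dilithium dianion 22 (not isolated)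
Conditions: LiN(i-Pr)2 (2.1 equiv), THF, −78 to −20 °C; MeI (1.0 equiv), −78 °C
Reagents that add atoms: methyl iodide, CI
Why: in the dianion the localised C9/C8 ketone enolate is far more nucleophilic than the sulfone-stabilised enolate, so one equivalent of MeI should alkylate C8 only (dianion alkylation at the less stabilised site).

Step 13
Reactants: 23 8-methyl β-keto sulfone
Product: 26 8'-methyl-7',9'-dione (enolisable 2-methyl-1,3-dione; 3'-oxo-2'-sulfone retained), via α-methoxy hydroperoxide 24 (not isolated), via TEMPO adduct 25 (not isolated)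
Conditions: O3, MeOH/CH2Cl2, −78 °C; then FeSO4·7H2O, TEMPO, −78 °C to rt; then mCPBA (1.1 equiv), CH2Cl2, 0 °C
Reagents that add atoms: TEMPO, CC1(C)CCCC(C)(C)N1[O]
Why: the same iron-induced fragmentation as in step 2 gives the C7 radical, which the nitroxyl traps, and peracid oxidation of the alkoxyamine gives the ketone (ozonolytic oxodealkenylation), so the carvone side chain becomes the C7' carbonyl.

Step 14
Reactants: 26 2-methyl-1,3-dione
Product: 27 ring A'/B' vinylogous ester (7'-isobutoxy-8'-methyl-7'-en-9'-one)
Conditions: i-BuOH, TsOH·H2O (cat.), benzene, reflux, Dean–Stark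
Reagents that add atoms: isobutanol, CC(C)CO
Why: acid-catalysed enol etherification of the dione should occur at the unhindered C7' carbonyl and leave the carbonyl on C9' next to quaternary C10' (the less strained regioisomer under equilibrating conditions), while the hindered β-keto sulfone ketone does not react.

Step 15
Reactants: 21 ring A/B iodide; 27 ring A'/B' vinylogous ester
Product: 31 2'-(phenylsulfonyl)lamesticumin C, via alkyllithium 28 (not isolated), via sodium enolate 29 (not isolated), via tertiary alkoxide adduct 30 (not isolated)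
Conditions: 21, t-BuLi (2.0 equiv), Et2O/pentane, −78 °C; 27, NaH (1.0 equiv), THF, 0 °C; combine, −78 to 0 °C; then 2 M HCl, THF/MeOH, rt
Reagents that add atoms: water, O
Why: iodine–lithium exchange gives the primary alkyllithium, which adds 1,2 to the C9' carbonyl while the β-keto sulfone is shielded as its sodium enolate, and aqueous acid then ionises the tertiary allylic alcohol, hydrolyses the enol ether to the transposed 8'-en-7'-one (Stork–Danheiser transposition) and cleaves the silyl ether, with no new stereocentre because C9' becomes sp2.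

Step 16
Reactants: 31 2'-(phenylsulfonyl)lamesticumin C
Product: 32 lamesticumin C
Conditions: SmI2 (2.5 equiv), THF/MeOH, −78 °C
Reagents that add atoms: none
Why: reductive desulfonylation of the β-keto sulfone by divalent samarium is fast at −78 °C and should leave the tetrasubstituted enone, the exocyclic alkene and the free alcohol untouched, releasing the C3' ketone.

**Compound list**

1 | (R)-(−)-carvone | CC1=CC[C@H](CC1=O)C(C)=C | starting material
2 | methyl isobutyrate | COC(=O)C(C)C | starting material
3 | phenyl vinyl sulfone | C=CS(=O)(=O)c1ccccc1 | starting material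
4 | lithium enolate of methyl isobutyrate | COC(O[Li])=C(C)C | intermediate
5 | lithium enolate of the 1,4-adduct (ester arm on C5 trans to isopropenyl) | COC(=O)C(C)(C)[C@@H]1C[C@@H](C(C)=C)CC(O[Li])=C1C | intermediate
6 | α-lithio sulfone after the second Michael addition (C10 quaternary) | COC(=O)C(C)(C)[C@@H]1C[C@@H](C(C)=C)CC(=O)[C@@]1(C)CC([Li])S(=O)(=O)c1ccccc1 | intermediate
7 | 7α-isopropenyl-4,4,10β-trimethyl-2-(phenylsulfonyl)-trans-decalin-3,9-dione (5α-H, C2 epimers) | O=C1C[C@H](C(C)=C)C[C@H]2C(C)(C)C(=O)C(S(=O)(=O)c3ccccc3)C[C@]12C | intermediate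
8 | α-methoxy hydroperoxide from ozonolysis of 7 | O=C1C[C@H](C(C)(OC)OO)C[C@H]2C(C)(C)C(=O)C(S(=O)(=O)c3ccccc3)C[C@]12C | intermediate
9 | 4,4,10β-trimethyl-2-(phenylsulfonyl)-trans-decalin-3,9-dione (5α-H) | O=C1CCC[C@H]2C(C)(C)C(=O)C(S(=O)(=O)c3ccccc3)C[C@]12C | intermediate
10 | dipotassium dianion of 9 (C3 and C9 enolates) | [K]OC1=CCC[C@H]2C(C)(C)C(O[K])=C(S(=O)(=O)c3ccccc3)C[C@]12C | intermediate
11 | Δ8 C9-enol triflate, 3-oxo-2-(phenylsulfonyl) | O=S(=O)(OC1=CCC[C@H]2C(C)(C)C(=O)C(S(=O)(=O)c3ccccc3)C[C@]12C)C(F)(F)F | intermediate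
12 | Δ8 C9-enol triflate, 3-oxo | O=S(=O)(OC1=CCC[C@H]2C(C)(C)C(=O)CC[C@]12C)C(F)(F)F | intermediate
13 | Δ8 C9-enol triflate, 3β-hydroxy | O=S(=O)(OC1=CCC[C@H]2C(C)(C)[C@@H](O)CC[C@]12C)C(F)(F)F | intermediate
14 | Δ8 C9-enol triflate, 3β-triethylsilyloxy | O=S(=O)(OC1=CCC[C@H]2C(C)(C)[C@@H](O[Si](CC)(CC)CC)CC[C@]12C)C(F)(F)F | intermediate
15 | 9-vinyl Δ8 diene, 3β-triethylsilyloxy | C=CC1=CCC[C@H]2C(C)(C)[C@@H](O[Si](CC)(CC)CC)CC[C@]12C | intermediate
16 | B-alkyl-9-BBN adduct of 15 | B1(CCC2=CCC[C@H]3C(C)(C)[C@@H](O[Si](CC)(CC)CC)CC[C@]23C)C2CCCC1CCC2 | intermediate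
17 | 2-(3β-triethylsilyloxy-Δ8-en-9-yl)ethanol | OCCC1=CCC[C@H]2C(C)(C)[C@@H](O[Si](CC)(CC)CC)CC[C@]12C | intermediate
18 | 9-(2-iodoethyl) Δ8 alkene, 3β-triethylsilyloxy | ICCC1=CCC[C@H]2C(C)(C)[C@@H](O[Si](CC)(CC)CC)CC[C@]12C | intermediate
19 | 8α-boryl-9β-(2-iodoethyl) intermediate (9α-H) | ICC[C@H]1[C@H](B)CC[C@H]2C(C)(C)[C@@H](O[Si](CC)(CC)CC)CC[C@]12C | intermediate
20 | 8-oxo-9β-(2-iodoethyl), 3β-triethylsilyloxy (9α-H) | O=C1CC[C@H]2C(C)(C)[C@@H](O[Si](CC)(CC)CC)CC[C@]2(C)[C@H]1CCI | intermediate
21 | 8-methylene-9β-(2-iodoethyl), 3β-triethylsilyloxy (ring A/B iodide) | C=C1CC[C@H]2C(C)(C)[C@@H](O[Si](CC)(CC)CC)CC[C@]2(C)[C@H]1CCI | intermediate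
22 | dilithium dianion of 7 | [Li]OC1=C[C@H](C(C)=C)C[C@H]2C(C)(C)C(O[Li])=C(S(=O)(=O)c3ccccc3)C[C@]12C | intermediate
23 | 8-methyl derivative of 7 (C8 epimers) | O=C1C(C)[C@H](C(C)=C)C[C@H]2C(C)(C)C(=O)C(S(=O)(=O)c3ccccc3)C[C@]12C | intermediate
24 | α-methoxy hydroperoxide from ozonolysis of 23 | O=C1C(C)[C@H](C(C)(OC)OO)C[C@H]2C(C)(C)C(=O)C(S(=O)(=O)c3ccccc3)C[C@]12C | intermediate
25 | 7'-(2,2,6,6-tetramethylpiperidin-1-yloxy) adduct | O=C1C(C)C(ON3C(C)(C)CCCC3(C)C)C[C@H]2C(C)(C)C(=O)C(S(=O)(=O)c4ccccc4)C[C@]12C | intermediate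
26 | 8'-methyl-3',7',9'-trione bearing the 2'-sulfone | O=C1C(C)C(=O)C[C@H]2C(C)(C)C(=O)C(S(=O)(=O)c3ccccc3)C[C@]12C | intermediate
27 | 7'-isobutoxy-8'-methyl-7'-en-9'-one, 3'-oxo-2'-sulfone (ring A'/B' vinylogous ester) | O=C1C(C)=C(OCC(C)C)C[C@H]2C(C)(C)C(=O)C(S(=O)(=O)c3ccccc3)C[C@]12C | intermediate
28 | primary alkyllithium from 21 | C=C1CC[C@H]2C(C)(C)[C@@H](O[Si](CC)(CC)CC)CC[C@]2(C)[C@H]1CC[Li] | intermediate
29 | sodium enolate of 27 (β-keto sulfone enolate) | O=C1C(C)=C(OCC(C)C)C[C@H]2C(C)(C)C(O[Na])=C(S(=O)(=O)c3ccccc3)C[C@]12C | intermediate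
30 | 1,2-adduct: C9' tertiary lithium alkoxide, enol ether and sodium enolate intact | C=C1CC[C@H]2C(C)(C)[C@@H](O[Si](CC)(CC)CC)CC[C@]2(C)[C@H]1CCC1(O[Li])C(C)=C(OCC(C)C)C[C@H]2C(C)(C)C(O[Na])=C(S(=O)(=O)c3ccccc3)C[C@]12C | intermediate
31 | 2'-(phenylsulfonyl)lamesticumin C (C2' epimers) | C=C1CC[C@H]2C(C)(C)[C@@H](O)CC[C@]2(C)[C@H]1CCC1=C(C)C(=O)C[C@H]2C(C)(C)C(=O)C(S(=O)(=O)c3ccccc3)C[C@]12C | intermediate
32 | lamesticumin C | C=C1CC[C@H]2C(C)(C)[C@@H](O)CC[C@]2(C)[C@H]1CCC1=C(C)C(=O)C[C@H]2C(C)(C)C(=O)CC[C@]12C | target

**Totals**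

Total step count: 16. Longest linear sequence: 13 steps (steps 1 to 11, then 15 and 16).

**Steps most likely to fail, with fallbacks**

Step 1 (proposed new method). What may go wrong: 1,2-addition or proton transfer between the ester enolate and carvone instead of conjugate addition; slow uptake of the vinyl sulfone by the hindered tetrasubstituted enolate, with enolate equilibration and multiple additions; stalling before the Claisen closure. Fallback, from 1 back to 7, in isolated stages of known chemistry: the commercial silyl ketene acetal 1-methoxy-2-methyl-1-(trimethylsiloxy)propene is added to 1 in a Mukaiyama–Michael reaction run with silyl transfer (catalytic Me3SiOTf, CH2Cl2, −78 °C), giving the trimethylsilyl enol ether of the 1,4-adduct F1. MeLi (THF, 0 °C) then releases the regiodefined lithium enolate 5, which is treated with 3 and quenched with NH4Cl to give the isolated keto ester sulfone F2. F2 is cyclised on its own with KOt-Bu (2.2 equiv, THF, 0 °C to rt; sulfone–ester Dieckmann condensation), and the route is rejoined at 7.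

Step 15. What may go wrong: deprotonation of the vinylogous ester at C6' or simple quenching of the alkyllithium instead of 1,2-addition to the hindered C9' carbonyl; a wrong enol-ether regioisomer from step 14 would also misplace the chain. Fallback, from 23 (with 21 as before) back to 31, which also bypasses steps 13 and 14: 23 is ozonised in MeOH to 24, and the hydroperoxide is fragmented with Cu(OAc)2 and FeSO4·7H2O (oxidative elimination of the C7 radical by divalent copper), followed by DBU to bring the double bond into conjugation, giving the 8'-methyl-7'-en-9'-one F3. NaH converts F3 into its sodium enolate F4, and the alkyllithium 28 is added 1,2 to the more electrophilic enone carbonyl to give the tertiary allylic alcohol F5. Pyridinium chlorochromate then effects the oxidative 1,3-transposition (Dauben-type) to the silyl-protected sulfonyl enone F6, and 2 M HCl in THF/MeOH removes the silyl ether, rejoining the route at 31.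

Step 10. What may go wrong: incomplete hydroboration of the hindered trisubstituted alkene, poor facial selectivity, or loss of the silyl ether and over-oxidation during the chromate stage. Fallback, from 17 back to 21, with the iodide introduced last: the primary alcohol 17 is protected as the 4-methoxybenzyl ether F7 (NaH, 4-methoxybenzyl chloride, THF/DMF). The Δ8 alkene is hydroborated with BH3·THF to the 8α-boryl intermediate F8 and oxidised with NaOH/H2O2 to the 8α-alcohol F9. Dess–Martin oxidation gives the 8-ketone F10, and Wittig methylenation (Ph3P=CH2, THF) gives the 8-methylene ether F11. DDQ (CH2Cl2/H2O) frees the primary alcohol F12, and I2/PPh3/imidazole converts it into 21.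

**Further compounds**

F1 | step 1 | trimethylsilyl enol ether of the 1,4-adduct of methyl isobutyrate and carvone | COC(=O)C(C)(C)[C@@H]1C[C@@H](C(C)=C)CC(O[Si](C)(C)C)=C1C
F2 | step 1 | keto ester sulfone (open-chain precursor of 7, C10 quaternary) | COC(=O)C(C)(C)[C@@H]1C[C@@H](C(C)=C)CC(=O)[C@@]1(C)CCS(=O)(=O)c1ccccc1
F3 | step 15 | 8'-methyl-7'-en-9'-one, 3'-oxo-2'-sulfone | O=C1C(C)=CC[C@H]2C(C)(C)C(=O)C(S(=O)(=O)c3ccccc3)C[C@]12C
F4 | step 15 | sodium enolate of F3 | O=C1C(C)=CC[C@H]2C(C)(C)C(O[Na])=C(S(=O)(=O)c3ccccc3)C[C@]12C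
F5 | step 15 | C9' tertiary allylic alcohol from 28 and F4 | C=C1CC[C@H]2C(C)(C)[C@@H](O[Si](CC)(CC)CC)CC[C@]2(C)[C@H]1CCC1(O)C(C)=CC[C@H]2C(C)(C)C(=O)C(S(=O)(=O)c3ccccc3)C[C@]12C
F6 | step 15 | 3-O-triethylsilyl-2'-(phenylsulfonyl)lamesticumin C | C=C1CC[C@H]2C(C)(C)[C@@H](O[Si](CC)(CC)CC)CC[C@]2(C)[C@H]1CCC1=C(C)C(=O)C[C@H]2C(C)(C)C(=O)C(S(=O)(=O)c3ccccc3)C[C@]12C
F7 | step 10 | 4-methoxybenzyl ether of 17 | COc1ccc(COCCC2=CCC[C@H]3C(C)(C)[C@@H](O[Si](CC)(CC)CC)CC[C@]23C)cc1
F8 | step 10 | 8α-boryl intermediate from F7 (9α-H) | COc1ccc(COCC[C@H]2[C@H](B)CC[C@H]3C(C)(C)[C@@H](O[Si](CC)(CC)CC)CC[C@]23C)cc1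
F9 | step 10 | 8α-alcohol (9α-H) | COc1ccc(COCC[C@H]2[C@H](O)CC[C@H]3C(C)(C)[C@@H](O[Si](CC)(CC)CC)CC[C@]23C)cc1
F10 | step 10 | 8-ketone (9α-H) | COc1ccc(COCC[C@H]2C(=O)CC[C@H]3C(C)(C)[C@@H](O[Si](CC)(CC)CC)CC[C@]23C)cc1
F11 | step 10 | 8-methylene 4-methoxybenzyl ether | COc1ccc(COCC[C@H]2C(=C)CC[C@H]3C(C)(C)[C@@H](O[Si](CC)(CC)CC)CC[C@]23C)cc1
F12 | step 10 | 2-(3β-triethylsilyloxy-8-methylene-9β-yl)ethanol | OCC[C@H]1C(=C)CC[C@H]2C(C)(C)[C@@H](O[Si](CC)(CC)CC)CC[C@]12C
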